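The complex with one exchanged is the product to watch here, and by the charges it can reach at most 50.0 % of the starting complex.

    starting complex + incoming ligand ⇌ leaving ligand + complex with one exchanged (K1 = 25, k1 = 1.5 × 10⁻⁴ M⁻¹ s⁻¹)
    complex with one exchanged + incoming ligand ⇌ leaving ligand + complex with two exchanged (K2 = 0.64, k2 = 1.5 × 10⁻⁴ M⁻¹ s⁻¹)
    complex with two exchanged + incoming ligand ⇌ leaving ligand + complex with three exchanged (K3 = 0.82, k3 = 1.2 × 10⁻⁴ M⁻¹ s⁻¹)
    complex with three exchanged + incoming ligand ⇌ leaving ligand + complex with four exchanged (K4 = 26, k4 = 2.2 × 10⁻⁵ M⁻¹ s⁻¹)
    starting complex ⇌ dormant form (K5 = 0.74, k5 = 1.5 × 10⁻⁴ s⁻¹)
    starting complex + complex with four exchanged → side product (k6 = 4.5 × 10⁻⁵ M⁻¹ s⁻¹)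
    crystals ⇌ leaving ligand, rate k7*(cs7 - [leaving ligand]) while solid is left; crystals form when [leaving ligand] > cs7 (cs7 = 0.27 M, k7 = 0.0054 s⁻¹)

starting complex 0.50 M (in portions, 4); incoming ligand 0.500 equiv; time 10 d; the portions of starting complex follow each other after 40 min, the first at the start

- a species is counted by the starting complex in it: one side product counts as two
- amounts and yields of leaving ligand count crystals too
- given per volume of solution although it is solid: crystals
- what has gone from starting complex into another species counts as reacted, even if it can come back
- the reaction counts as stopped when no species that holds the starting complex changes by six tenths of a point or more over the second half of the time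
- run time (flask): 10 d

- which holds at 10 d: what has brought the reaction to rest, or that it has not come to rest (all of the starting complex has reacted / the incoming ligand has run out first / it is still moving / forward and back rates have come level)
- conversion of starting complex at 10 d
- amount of complex with one exchanged at 10 d, in percent of the starting complex charged
- amount of complex with two exchanged at 10 d, in percent of the starting complex charged
- amount of complex with four exchanged if the flask were left three thousand times as long, in percent of the starting complex charged

*Does this flask come to rest in the time?* I expect so, because the first exchange has a forward half-life of 0.21 d as charged and the dormant form relaxes with a half-life of 0.546 h, both far shorter than the 10 d allowed. The leaving ligand also cannot pass 0.250 M, which is less than its solubility of 0.27 M, so no crystals pull the exchange onward, and I commit to forward and back rates coming level.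

*What do you carry from this?* I carry the apparent exchange constant, 14.4, which is the constant of the first exchange divided by one plus the constant of the dormant form. Starting complex and dormant form share the unexchanged part in a fixed ratio, so the exchange sees them as one pool, and this constant equals the square of the exchanged fraction over the pool fraction times the leftover incoming ligand, all as fractions of the charge.

*Where do you begin?* The incoming ligand is the limiting reagent, so I treat the exchanged fraction as the large thing and the leftover as its small correction. Setting the exchanged fraction at the ceiling gives a leftover of 3.48 %, and putting that back gives 2.82 %, so 47.2 % of the charge has been exchanged.

*But the second exchange is as quick as the first, 0.21 d against 0.21 d as charged, so why is your figure safe?* At rest its constant counts rather than its speed: the ratio of complex with two exchanged to complex with one exchanged is 0.64 times leftover over leaving ligand, or 3.82 %. Each complex with two exchanged has released two leaving ligands, so I reckon 43.8 % of the complex with one exchanged and 1.67 % of the complex with two exchanged. The starting complex is then the pool's share, which makes the conversion 68.7 %.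

*And the complex with four exchanged?* Reckoned at the charges, the side-product step takes it with a half-life of 0.36 d, shorter than the 1.5 d of the fourth exchange that supplies it, so I expect a trace.

The forecast says forward and back rates have come level, with conversion 68.6 %, 43.4 % of the complex with one exchanged, 1.5 % of the complex with two exchanged and <0.001 % of the complex with four exchanged in the long run, close to my figures but not the same. For the last it argues that “the starting complex removes it to side product far faster than the slow fourth exchange can supply it”.

The outcome in the flask is that forward and back rates have come level, with conversion 68.7 %, 43.7 % of the complex with one exchanged, 1.56 % of the complex with two exchanged and 0 % of the complex with four exchanged in the long run.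

Its leftover incoming ligand, 5.3 % of its own charge, is 2.65 % of the starting complex, against my 2.82 %. The flask with 0.200 equiv of incoming ligand keeps the same 14.4, with its ceiling at 20.0 % of the charge. The leftover comes to 0.348 %, then 0.335 %, which puts the leaving ligand at 0.0983 M. That flask holds 0.0984 M of leaving ligand and a leftover of 0.327 % of the starting complex, with 19.2 % once exchanged.

The numbers were drawn at random within sensible limits; the result is computed.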